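**Plan**

Germacrane numbering is used: ring carbons C1–C10, lactone carbons C11–C13 on C7, methyl C14 on C10, methyl C15 on C4.
Retrosynthesis cuts, in this order: C1–C10 together with C1–O (the 1,10-oxirane read as a C10 methyl ketone plus a one-carbon sulfonium ylide at C1); the two angelate C–O bonds; C7–C11 and the C8–O acyl bond (pyruvate aldol lactonisation); C7–C8 (aldol); what remains is a C1–C7 epoxy methyl ketone made from ethyl but-2-ynoate.
Forward order: the trans-4,5-oxirane (step 3), the full chain C1–C10 (step 8), the γ-lactone (step 10), then the ten-membered carbocycle and the cis-1,10-oxirane together in the last step.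
Enabling feature: C1–C10 is the C–C bond of an oxirane whose C10 bears the methyl C14, so C10 is a latent methyl ketone and C1 a latent ylide carbon; the trans-fused lactone ring (C7, C8, O, C12, C11) and the trans-4,5-oxirane are two rigid turns that bring C1 near C10.
Helpers: two terminal CH2 groups mask the C1 aldehyde and the C10 ketone until ozonolysis; a phenylthio group on C1 carries the ylide and leaves as diphenyl sulfide.
Stereochemistry: C4 and C5 from a Sharpless epoxidation, C8 from a reagent-controlled boron aldol, C7 and C11 relayed from C8 in the aldol lactonisation, C6 from a chelation-controlled reduction, C1 and C10 from the fold of the chain in the ring closure.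

Key step: step 16

Remark: the target is taken as drawn in the SMILES, that is (1R,4S,5S,6S,7S,8R,10S,11R), with a cis-fused 1,10-oxirane, a trans-fused 4,5-oxirane and two (2Z)-2-methylbut-2-enoates (angelates).

**Route**

Step 1
Reactants: 1 ethyl but-2-ynoate
Product: 2 ethyl (2E)-3-methylhepta-2,6-dienoate
Conditions: but-3-en-1-ylMgBr, CuBr·SMe2, THF, −40 °C; then 1, −78 °C; NH4Cl aq., −78 °C
Reagents that add atoms: but-3-en-1-ylmagnesium bromide, C=CCC[Mg]Br
Why: organocopper conjugate addition (syn carbocupration) to the ynoate and protonation at −78 °C should give the 2E ester, the geometry that later makes the C4–C5 oxirane trans.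

Step 2
Reactants: 2 ethyl (2E)-3-methylhepta-2,6-dienoate
Product: 3 (2E)-3-methylhepta-2,6-dien-1-ol
Conditions: iBu2AlH, CH2Cl2, −78 °C; potassium sodium tartrate aq.
Reagents that add atoms: none
Why: aluminium hydride 1,2-reduction of the enoate to the allylic alcohol; no stereocentre is formed.

Step 3
Reactants: 3 (2E)-3-methylhepta-2,6-dien-1-ol
Product: 4 [(2S,3S)-3-(but-3-en-1-yl)-3-methyloxiran-2-yl]methanol
Conditions: Ti(OiPr)4 (10 mol %), L-(+)-diethyl tartrate (12 mol %), t-BuOOH, molecular sieves 4 Å, CH2Cl2, −20 °C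
Reagents that add atoms: tert-butyl hydroperoxide, CC(C)(C)OO
Why: Sharpless asymmetric epoxidation; with L-(+)-tartrate the oxygen should go to the face that gives the (2S,3S)-epoxy alcohol (as with geraniol), setting C4 and C5 by reagent control.

Step 4
Reactants: 4 [(2S,3S)-3-(but-3-en-1-yl)-3-methyloxiran-2-yl]methanol
Product: 5 (2R,3S)-3-(but-3-en-1-yl)-3-methyloxirane-2-carbaldehyde
Conditions: Dess–Martin periodinane, NaHCO3, CH2Cl2, 0 °C
Reagents that add atoms: none
Why: buffered Dess–Martin oxidation of the primary alcohol should give the epoxy aldehyde without epimerisation at C5.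

Step 5
Reactants: 5 (2R,3S)-3-(but-3-en-1-yl)-3-methyloxirane-2-carbaldehyde
Product: 6 1-[(2S,3S)-3-(but-3-en-1-yl)-3-methyloxiran-2-yl]ethan-1-ol (both carbinol epimers)
Conditions: MeMgBr, THF, −78 °C; NH4Cl aq.
Reagents that add atoms: methylmagnesium bromide, C[Mg]Br
Why: Grignard addition to the aldehyde; the new carbinol centre forms as an epimer mixture that step 6 removes.

Step 6
Reactants: 6 1-[(2S,3S)-3-(but-3-en-1-yl)-3-methyloxiran-2-yl]ethan-1-ol
Product: 7 1-[(2R,3S)-3-(but-3-en-1-yl)-3-methyloxiran-2-yl]ethan-1-one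
Conditions: Dess–Martin periodinane, NaHCO3, CH2Cl2, 0 °C → rt
Reagents that add atoms: none
Why: Dess–Martin oxidation to the epoxy methyl ketone, whose only readily enolisable position is the methyl group (C7).

Step 7
Reactants: 8 3-methylbut-3-en-1-ol
Product: 9 3-methylbut-3-enal
Conditions: Dess–Martin periodinane, NaHCO3, CH2Cl2, 0 °C; filtered solution used at once
Reagents that add atoms: none
Why: Dess–Martin oxidation under mild, non-basic conditions should avoid isomerisation of the β,γ-unsaturated aldehyde into conjugation.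

Step 8
Reactants: 7 1-[(2R,3S)-3-(but-3-en-1-yl)-3-methyloxiran-2-yl]ethan-1-one; 9 3-methylbut-3-enal
Product: 11 (3R)-1-[(2R,3S)-3-(but-3-en-1-yl)-3-methyloxiran-2-yl]-3-hydroxy-5-methylhex-5-en-1-one, via diisopinocampheylboron enolate 10 (not isolated)
Conditions: (+)-Ipc2BCl, Et3N, Et2O, −78 → 0 °C; then 9, −78 → −20 °C; then H2O2, pH 7 buffer, MeOH, 0 °C
Reagents that add atoms: none
Why: boron-mediated aldol reaction of a methyl ketone; the enolate 10 from the (+)-reagent is expected to add to the Si face of aldehyde 9 in a cyclic transition state and so set C8 as R by reagent control.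

Step 9
Reactants: 11 (3R)-1-[(2R,3S)-3-(but-3-en-1-yl)-3-methyloxiran-2-yl]-3-hydroxy-5-methylhex-5-en-1-one
Product: 12 (4R)-6-[(2R,3S)-3-(but-3-en-1-yl)-3-methyloxiran-2-yl]-2-methyl-6-oxohex-1-en-4-yl 2-oxopropanoate
Conditions: pyruvic acid, DCC, DMAP (5 mol %), CH2Cl2, −20 → 0 °C
Reagents that add atoms: pyruvic acid, CC(=O)C(=O)O
Why: Steglich esterification of the secondary alcohol places the C11–C13 unit on the C8 oxygen; no stereocentre changes.

Step 10
Reactants: 12 (4R)-6-[(2R,3S)-3-(but-3-en-1-yl)-3-methyloxiran-2-yl]-2-methyl-6-oxohex-1-en-4-yl 2-oxopropanoate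
Product: 13 (3R,4R,5R)-4-[(2R,3S)-3-(but-3-en-1-yl)-3-methyloxirane-2-carbonyl]-3-hydroxy-3-methyl-5-(2-methylprop-2-en-1-yl)oxolan-2-one
Conditions: LiN(SiMe3)2, THF, −78 → −40 °C; AcOH, −78 °C
Reagents that add atoms: none
Why: intramolecular aldol addition (5-exo-trig) of the C7 lithium enolate to the tethered pyruvate ketone closes the γ-lactone; C7 should end trans to the C8 side chain, and lithium chelation of the enolate oxygen with the pyruvate ketone oxygen should place the C11 oxygen cis to the C6 acyl group (11R), which is also the more stable arrangement.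

Step 11
Reactants: 13 (3R,4R,5R)-4-[(2R,3S)-3-(but-3-en-1-yl)-3-methyloxirane-2-carbonyl]-3-hydroxy-3-methyl-5-(2-methylprop-2-en-1-yl)oxolan-2-one
Product: 14 (3R,4R,5R)-4-{(S)-[(2S,3S)-3-(but-3-en-1-yl)-3-methyloxiran-2-yl](hydroxy)methyl}-3-hydroxy-3-methyl-5-(2-methylprop-2-en-1-yl)oxolan-2-one
Conditions: Zn(BH4)2, Et2O, −20 °C
Reagents that add atoms: none
Why: chelation-controlled hydride reduction; zinc bridging the C6 carbonyl and the oxirane oxygen, reinforced by the C11 hydroxyl, should expose the face that gives the anti epoxy alcohol (6S), which is also 1,3-syn to the C11 oxygen.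

Step 12
Reactants: 14 (3R,4R,5R)-4-{(S)-[(2S,3S)-3-(but-3-en-1-yl)-3-methyloxiran-2-yl](hydroxy)methyl}-3-hydroxy-3-methyl-5-(2-methylprop-2-en-1-yl)oxolan-2-one
Product: 15 (3R,4S,5R)-4-{(S)-[(2S,3S)-3-(but-3-en-1-yl)-3-methyloxiran-2-yl][(2Z)-2-methylbut-2-enoyloxy]methyl}-3-methyl-5-(2-methylprop-2-en-1-yl)-2-oxooxolan-3-yl (2Z)-2-methylbut-2-enoate
Conditions: angelic acid, 2,4,6-trichlorobenzoyl chloride, Et3N, toluene, rt; then 14, toluene, 80 °C
Reagents that add atoms: angelic acid ((2Z)-2-methylbut-2-enoic acid), C/C=C(/C)C(=O)O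
Why: Yamaguchi-type esterification with the preformed mixed anhydride and no nucleophilic catalyst, conditions that should keep the Z geometry, acylates both hydroxyls; no stereocentre changes.

Step 13
Reactants: 15 (3R,4S,5R)-4-{(S)-[(2S,3S)-3-(but-3-en-1-yl)-3-methyloxiran-2-yl][(2Z)-2-methylbut-2-enoyloxy]methyl}-3-methyl-5-(2-methylprop-2-en-1-yl)-2-oxooxolan-3-yl (2Z)-2-methylbut-2-enoate
Product: 16 (3R,4S,5R)-3-methyl-4-{(S)-[(2Z)-2-methylbut-2-enoyloxy][(2S,3S)-3-methyl-3-(3-oxopropyl)oxiran-2-yl]methyl}-2-oxo-5-(2-oxopropyl)oxolan-3-yl (2Z)-2-methylbut-2-enoate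
Conditions: O3, CH2Cl2, −78 °C (Sudan Red 7B as end-point indicator); then PPh3, −78 °C → rt
Reagents that add atoms: ozone, [O-][O+]=O
Why: ozonolysis; the monosubstituted and the 1,1-disubstituted alkene are far more electron-rich than the two conjugated angelate alkenes, so titration to the indicator end point should cleave only those two and unmask the C1 aldehyde and the C10 ketone.

Step 14
Reactants: 16 (3R,4S,5R)-3-methyl-4-{(S)-[(2Z)-2-methylbut-2-enoyloxy][(2S,3S)-3-methyl-3-(3-oxopropyl)oxiran-2-yl]methyl}-2-oxo-5-(2-oxopropyl)oxolan-3-yl (2Z)-2-methylbut-2-enoate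
Product: 17 (3R,4S,5R)-4-{(S)-[(2S,3S)-3-(3-hydroxypropyl)-3-methyloxiran-2-yl][(2Z)-2-methylbut-2-enoyloxy]methyl}-3-methyl-2-oxo-5-(2-oxopropyl)oxolan-3-yl (2Z)-2-methylbut-2-enoate
Conditions: NaBH4, CH2Cl2/EtOH, −78 °C
Reagents that add atoms: none
Why: hydride reduction at −78 °C, where the aldehyde should react much faster than the methyl ketone, the lactone and the esters.

Step 15
Reactants: 17 (3R,4S,5R)-4-{(S)-[(2S,3S)-3-(3-hydroxypropyl)-3-methyloxiran-2-yl][(2Z)-2-methylbut-2-enoyloxy]methyl}-3-methyl-2-oxo-5-(2-oxopropyl)oxolan-3-yl (2Z)-2-methylbut-2-enoate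
Product: 18 (3R,4S,5R)-3-methyl-4-{(S)-[(2Z)-2-methylbut-2-enoyloxy][(2S,3S)-3-methyl-3-[3-(phenylsulfanyl)propyl]oxiran-2-yl]methyl}-2-oxo-5-(2-oxopropyl)oxolan-3-yl (2Z)-2-methylbut-2-enoate
Conditions: PhSH, PPh3, DIAD, THF, 0 °C
Reagents that add atoms: thiophenol, Sc1ccccc1
Why: Mitsunobu thioetherification of the primary alcohol under neutral conditions puts the phenylthio ylide handle on C1.

Step 16
Reactants: 18 (3R,4S,5R)-3-methyl-4-{(S)-[(2Z)-2-methylbut-2-enoyloxy][(2S,3S)-3-methyl-3-[3-(phenylsulfanyl)propyl]oxiran-2-yl]methyl}-2-oxo-5-(2-oxopropyl)oxolan-3-yl (2Z)-2-methylbut-2-enoate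
Product: 21 (1R,4S,5S,6S,7S,8R,10S,11R)-6,11-bis[(2Z)-2-methylbut-2-enoyloxy]-1,10:4,5-diepoxygermacran-12,8-olide (target), via diphenylsulfonium ylide 19 (not isolated), via sulfonium alkoxide betaine 20 (not isolated)
Conditions: 2-(trimethylsilyl)phenyl trifluoromethanesulfonate (3 equiv, syringe pump), CsF, MeCN, 1 mM, 0 °C → rt
Reagents that add atoms: none
Why: Proposed new method: fluoride releases benzyne from the silyl aryl triflate, the thioether sulfur of 18 adds to it and the aryl anion takes a C1 proton through a five-membered transition state to give the diphenylsulfonium ylide 19; C1 of 19 then adds to the C10 methyl ketone (10-exo-trig closure of the carbocycle C1–C10) to give betaine 20, whose alkoxide expels diphenyl sulfide from C1 with inversion (3-exo-tet closure of the oxirane). The closest known reaction types are the Corey–Chaykovsky epoxidation of ketones by diphenylsulfonium alkylides, its intramolecular forms that close five- to seven-membered rings, and the formation of sulfonium ylides from thioethers and arynes; new here are the ring size and the use of a non-stabilised ylide made in this way. C10 is set by the ketone face that is attacked: the chain is expected to close in the usual germacrane fold with the C14 and C15 methyl groups on the same side of the ring, which leaves the carbonyl oxygen on the outer face and should give 10S. C1 follows from C10, because only the betaine with a gauche C2–C1–C10–C9 torsion can bring the alkoxide anti to the sulfonium group without a trans-cyclodecene-like twist in a ring that already holds a trans-oxirane and a trans-lactone, and it collapses to the cis-fused (1R) oxirane. The step needs the ylide to choose the ketone over the lactone and the two hindered conjugated esters (the ketone is the only unhindered, non-conjugated carbonyl) and needs ring closure to outrun intermolecular epoxidation, which the slow release of benzyne at 1 mM and the two rigid turns (trans-lactone at C7–C8, trans-oxirane at C4–C5) should secure. No base stronger than fluoride is present, so the β-acyloxy ketone and the Z esters should survive.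

**Compound list**

1 | ethyl but-2-ynoate | CC#CC(=O)OCC | starting material
2 | ethyl (2E)-3-methylhepta-2,6-dienoate | CCOC(=O)/C=C(\C)CCC=C | intermediate
3 | (2E)-3-methylhepta-2,6-dien-1-ol | OC/C=C(\C)CCC=C | intermediate
4 | [(2S,3S)-3-(but-3-en-1-yl)-3-methyloxiran-2-yl]methanol | C=CCC[C@]1(C)O[C@H]1CO | intermediate
5 | (2R,3S)-3-(but-3-en-1-yl)-3-methyloxirane-2-carbaldehyde | C=CCC[C@]1(C)O[C@H]1C=O | intermediate
6 | 1-[(2S,3S)-3-(but-3-en-1-yl)-3-methyloxiran-2-yl]ethan-1-ol (both carbinol epimers) | C=CCC[C@]1(C)O[C@H]1C(C)O | intermediate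
7 | 1-[(2R,3S)-3-(but-3-en-1-yl)-3-methyloxiran-2-yl]ethan-1-one | C=CCC[C@]1(C)O[C@H]1C(C)=O | intermediate
8 | 3-methylbut-3-en-1-ol | CC(=C)CCO | starting material
9 | 3-methylbut-3-enal | CC(=C)CC=O | intermediate
10 | diisopinocampheylboron enolate of 7 (O–B enolate, C6=C7 methylene; not isolated) | C=CCC[C@]1(C)O[C@H]1C(=C)OB([C@H]2C[C@H]3C[C@@H]([C@@H]2C)C3(C)C)[C@H]2C[C@H]3C[C@@H]([C@@H]2C)C3(C)C | intermediate
11 | (3R)-1-[(2R,3S)-3-(but-3-en-1-yl)-3-methyloxiran-2-yl]-3-hydroxy-5-methylhex-5-en-1-one | C=CCC[C@]1(C)O[C@H]1C(=O)C[C@H](O)CC(C)=C | intermediate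
12 | (4R)-6-[(2R,3S)-3-(but-3-en-1-yl)-3-methyloxiran-2-yl]-2-methyl-6-oxohex-1-en-4-yl 2-oxopropanoate | C=CCC[C@]1(C)O[C@H]1C(=O)C[C@H](OC(=O)C(C)=O)CC(C)=C | intermediate
13 | (3R,4R,5R)-4-[(2R,3S)-3-(but-3-en-1-yl)-3-methyloxirane-2-carbonyl]-3-hydroxy-3-methyl-5-(2-methylprop-2-en-1-yl)oxolan-2-one | C=CCC[C@]1(C)O[C@H]1C(=O)[C@@H]2[C@@H](CC(C)=C)OC(=O)[C@]2(C)O | intermediate
14 | (3R,4R,5R)-4-{(S)-[(2S,3S)-3-(but-3-en-1-yl)-3-methyloxiran-2-yl](hydroxy)methyl}-3-hydroxy-3-methyl-5-(2-methylprop-2-en-1-yl)oxolan-2-one | C=CCC[C@]1(C)O[C@H]1[C@@H](O)[C@@H]2[C@@H](CC(C)=C)OC(=O)[C@]2(C)O | intermediate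
15 | (3R,4S,5R)-4-{(S)-[(2S,3S)-3-(but-3-en-1-yl)-3-methyloxiran-2-yl][(2Z)-2-methylbut-2-enoyloxy]methyl}-3-methyl-5-(2-methylprop-2-en-1-yl)-2-oxooxolan-3-yl (2Z)-2-methylbut-2-enoate | C=CCC[C@]1(C)O[C@H]1[C@@H](OC(=O)/C(C)=C\C)[C@@H]2[C@@H](CC(C)=C)OC(=O)[C@]2(C)OC(=O)/C(C)=C\C | intermediate
16 | (3R,4S,5R)-3-methyl-4-{(S)-[(2Z)-2-methylbut-2-enoyloxy][(2S,3S)-3-methyl-3-(3-oxopropyl)oxiran-2-yl]methyl}-2-oxo-5-(2-oxopropyl)oxolan-3-yl (2Z)-2-methylbut-2-enoate | O=CCC[C@]1(C)O[C@H]1[C@@H](OC(=O)/C(C)=C\C)[C@@H]2[C@@H](CC(C)=O)OC(=O)[C@]2(C)OC(=O)/C(C)=C\C | intermediate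
17 | (3R,4S,5R)-4-{(S)-[(2S,3S)-3-(3-hydroxypropyl)-3-methyloxiran-2-yl][(2Z)-2-methylbut-2-enoyloxy]methyl}-3-methyl-2-oxo-5-(2-oxopropyl)oxolan-3-yl (2Z)-2-methylbut-2-enoate | OCCC[C@]1(C)O[C@H]1[C@@H](OC(=O)/C(C)=C\C)[C@@H]2[C@@H](CC(C)=O)OC(=O)[C@]2(C)OC(=O)/C(C)=C\C | intermediate
18 | (3R,4S,5R)-3-methyl-4-{(S)-[(2Z)-2-methylbut-2-enoyloxy][(2S,3S)-3-methyl-3-[3-(phenylsulfanyl)propyl]oxiran-2-yl]methyl}-2-oxo-5-(2-oxopropyl)oxolan-3-yl (2Z)-2-methylbut-2-enoate | c1ccccc1SCCC[C@]1(C)O[C@H]1[C@@H](OC(=O)/C(C)=C\C)[C@@H]2[C@@H](CC(C)=O)OC(=O)[C@]2(C)OC(=O)/C(C)=C\C | intermediate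
19 | diphenylsulfonium ylide of 18 (carbanion at C1; not isolated) | c1ccccc1[S+](c1ccccc1)[CH-]CC[C@]1(C)O[C@H]1[C@@H](OC(=O)/C(C)=C\C)[C@@H]2[C@@H](CC(C)=O)OC(=O)[C@]2(C)OC(=O)/C(C)=C\C | intermediate
20 | ten-membered betaine with the C1–C10 bond made: alkoxide on C10 (10S), diphenylsulfonio group on C1 on the side opposite to the later C1–O bond (not isolated) | c1ccccc1[S+](c1ccccc1)[C@H]4CC[C@]3(C)O[C@H]3[C@@H](OC(=O)/C(C)=C\C)[C@@H]2[C@@H](C[C@]4(C)[O-])OC(=O)[C@]2(C)OC(=O)/C(C)=C\C | intermediate
21 | (1R,4S,5S,6S,7S,8R,10S,11R)-6,11-bis[(2Z)-2-methylbut-2-enoyloxy]-1,10:4,5-diepoxygermacran-12,8-olide (CNP0219924.1) | C/C=C(/C)C(=O)O[C@H]1[C@@H]2[C@@H](C[C@]3(C)O[C@@H]3CC[C@]3(C)O[C@@H]13)OC(=O)[C@]2(C)OC(=O)/C(C)=C\C | target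

**Step count and risks**

Total step count: 16. Longest linear sequence: 15 steps (steps 1–6 and 8–16); step 7 is a one-step side branch.

Steps most likely to fail:

1. Step 16 (the proposed new method). What may go wrong: intermolecular epoxidation or decay of the non-stabilised ylide may outrun the ten-membered ring closure; the ylide may attack the wrong ketone face or close to the trans-fused oxirane (poor diastereoselectivity); the lactone carboxylate may be lost by β-elimination from the C10 ketone enolate. Fallback with known chemistry: it sets out from 15 and comes back at 21. Ring-closing metathesis of the two terminal alkenes of 15 (second-generation Hoveyda–Grubbs catalyst, toluene, 80 °C, 1 mM) should give the ring-closed (Z)-cyclodecene bis-angelate F1, with Z expected from ring strain. Epoxidation of the trisubstituted ring alkene from its outer face (mCPBA, NaHCO3, CH2Cl2, 0 °C), with the electron-poor angelate alkenes left alone, should then give 21.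

2. Step 10. What may go wrong: enolisation of the pyruvate methyl group with self-condensation, or β-elimination of pyruvate from the C7 enolate, may compete with ring closure; C11 control is lost if the closure is not chelated. Fallback: it sets out from 11 and comes back at 13. Silylation of 11 (Et3SiCl, imidazole, DMF) gives the triethylsilyl ether F2. Enol silylation (LiN(SiMe3)2, Me3SiCl, THF, −78 °C) gives the trimethylsilyl enol ether F3. A Mukaiyama aldol addition to methyl pyruvate catalysed by Cu(OTf)2 with the (R,R)-tert-butyl bis(oxazoline) ligand (divalent copper, Re-face attack on the chelated pyruvate) sets 11R under catalyst control and gives the hydroxy ester F4. HF·pyridine followed by a trace of Et3N removes the silyl ether, closes the lactone onto the methyl ester and equilibrates C7 to the trans arrangement, giving 13.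

3. Step 12. What may go wrong: acylation of the tertiary C11 hydroxyl may be slow, and during the long heating Z to E isomerisation of the angeloyl group or migration of the lactone to the C6 oxygen may take over. Fallback: it sets out from 14 and comes back at 15. Acylation with the smaller, non-conjugated 2-[bis(2,2,2-trifluoroethoxy)phosphoryl]propanoic acid (DCC, DMAP, CH2Cl2) gives the bis(phosphonopropanoate) F5. A Z-selective Horner–Wadsworth–Emmons olefination of both phosphonates with acetaldehyde (Still–Gennari conditions: KN(SiMe3)2, 18-crown-6, THF, −78 °C) then builds both angelate double bonds and gives 15.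

Further compounds
F1 | step 16 | (1(10)Z)-6,11-bis[(2Z)-2-methylbut-2-enoyloxy]-4,5-epoxygermacr-1(10)-en-12,8-olide (other centres as in 15) | C/C=C(/C)C(=O)O[C@H]1[C@@H]2[C@@H](C/C(C)=C\CC[C@]3(C)O[C@@H]13)OC(=O)[C@]2(C)OC(=O)/C(C)=C\C
F2 | step 10 | triethylsilyl ether of 11: (3R)-1-[(2R,3S)-3-(but-3-en-1-yl)-3-methyloxiran-2-yl]-5-methyl-3-(triethylsilyloxy)hex-5-en-1-one | C=CCC[C@]1(C)O[C@H]1C(=O)C[C@H](O[Si](CC)(CC)CC)CC(C)=C
F3 | step 10 | trimethylsilyl enol ether of F2 (C6–O–Si, C6=C7; either alkene geometry) | C=CCC[C@]1(C)O[C@H]1C(O[Si](C)(C)C)=C[C@H](O[Si](CC)(CC)CC)CC(C)=C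
F4 | step 10 | pyruvate aldol adduct: methyl (2R)-2-hydroxy-2-methyl-3-[(2R,3S)-3-(but-3-en-1-yl)-3-methyloxirane-2-carbonyl]-4-(triethylsilyloxy)-6-methylhept-6-enoate, 4R, both C3 epimers | C=CCC[C@]1(C)O[C@H]1C(=O)C([C@@](C)(O)C(=O)OC)[C@H](O[Si](CC)(CC)CC)CC(C)=C
F5 | step 12 | bis{2-[bis(2,2,2-trifluoroethoxy)phosphoryl]propanoate} of 14 (esters on the C6 and C11 oxygens; phosphonate α-carbons as epimer mixtures) | C=CCC[C@]1(C)O[C@H]1[C@@H](OC(=O)C(C)P(=O)(OCC(F)(F)F)OCC(F)(F)F)[C@@H]2[C@@H](CC(C)=C)OC(=O)[C@]2(C)OC(=O)C(C)P(=O)(OCC(F)(F)F)OCC(F)(F)F
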